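## Retrosynthetic overview

1. In the target, an upper 4-arylflavan-3-ol (rings A, C, B; 2R,3R,4S; 2,3-cis-3,4-trans) is bonded through C4 to C6 of ring D of a lower flavan-3,4-diol (rings D, F, E; 2S,3R,4R; 2,3-trans-3,4-cis).
2. Feature used: upper C4 is bonded to ring A carbon C4a, whose neighbour C8a carries O1, so C4 is the methide carbon of a ring A o-quinone methide. Its other neighbour C3 bears oxygen and is the α-carbon of benzyloxyacetaldehyde. Cutting C3–C4, with O1–C2 opened as a lactol, leaves a ring A/ring D o-hydroxybenzhydrol.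
3. The benzhydrol comes from a ring A salicylaldehyde and a ring D aryllithium. The ring D oxygen para to the carbinol is capped as an allyl ether.
4. Ring C forms first as the lactol. Ring B enters at the lactone level through a Weinreb ketone, C2 is set by chelate-controlled reduction, and ring C is closed again by Mitsunobu inversion (2,3-cis).
5. Ring F forms last. A Claisen shift moves the allyl group to C4a of ring D, where it becomes C4. O1–C2 comes from iridium-catalysed asymmetric allylic etherification, C3=C4 from ring-closing metathesis and the cis-diol from OsO4 anti to ring E. Global hydrogenolysis ends the route.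

Key step: step 7

Convention: flavan numbering is kept for open-chain intermediates. α and β mean below and above the plane in the usual drawing of each flavan unit (fused benzene ring left, O1 on top). The SMILES strings are decisive, because the CIP letter at upper C4 changes with ring D substitution.

Assumption: the (Ra,Rc,Rc) enantiomer of the binaphthol-derived bis(1-phenylethyl)phosphoramidite is taken as the one that gives the (R)-configured branched ether of step 16. Both enantiomers are sold, and the mirror-image ligand is used if a trial with 2-methoxyphenol shows the opposite sense.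

## Route

Step 1
Reactants: 1 2,3,4-trihydroxybenzaldehyde
Product: 2 3,4-bis(benzyloxy)-2-hydroxybenzaldehyde (ring A aldehyde)
Conditions: BnBr (2.05 equiv), K2CO3 (2.1 equiv), acetone, reflux
Reagents that add atoms: benzyl bromide BrCc1ccccc1
Why: Williamson etherification; the 2-OH is held in the intramolecular hydrogen bond to the formyl oxygen and is the least nucleophilic, so two equivalents of benzyl bromide should cap O3 and O4 only.

Step 2
Reactants: 3 2,3-dihydroxybenzaldehyde
Product: 4 2,3-bis(benzyloxy)benzaldehyde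
Conditions: BnBr (2.3 equiv), K2CO3, DMF, 60 °C
Reagents that add atoms: benzyl bromide BrCc1ccccc1
Why: Exhaustive Williamson benzylation of the catechol, with no competing site.

Step 3
Reactants: 4 2,3-bis(benzyloxy)benzaldehyde
Product: 6 2,3-bis(benzyloxy)phenol, via aryl formate 5 (not isolated)
Conditions: mCPBA, CH2Cl2, rt; then K2CO3 (cat.), MeOH, rt
Reagents that add atoms: 3-chloroperoxybenzoic acid OOC(=O)c1cccc(Cl)c1
Why: Baeyer–Villiger oxidation with migration of the electron-rich aryl group gives the formate, which base-catalysed transesterification with methanol cleaves to the phenol.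

Step 4
Reactants: 6 2,3-bis(benzyloxy)phenol
Product: 7 2,3-bis(benzyloxy)-4-bromophenol
Conditions: NBS (1.0 equiv), MeCN, –20 → 0 °C
Reagents that add atoms: N-bromosuccinimide O=C1CCC(=O)N1Br
Why: Electrophilic aromatic bromination; in acetonitrile NBS attacks phenols para to the free OH, here C4, which the 3-benzyloxy group also activates, so bromine lands on the future C6 of ring D.

Step 5
Reactants: 7 2,3-bis(benzyloxy)-4-bromophenol
Product: 8 1-(allyloxy)-2,3-bis(benzyloxy)-4-bromobenzene (ring D bromide)
Conditions: allyl bromide, K2CO3, DMF, rt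
Reagents that add atoms: allyl bromide C=CCBr
Why: Williamson allylation caps the oxygen para to bromine (future O1 of ring F), which blocks p-quinone methide formation in step 7 and later supplies C4 of ring F.

Step 6
Reactants: 2 3,4-bis(benzyloxy)-2-hydroxybenzaldehyde; 8 1-(allyloxy)-2,3-bis(benzyloxy)-4-bromobenzene
Product: 11 racemic [4-(allyloxy)-2,3-bis(benzyloxy)phenyl][3,4-bis(benzyloxy)-2-hydroxyphenyl]methanol, via sodium phenoxide 9 (not isolated), via aryllithium 10 (not isolated)
Conditions: (a) 2, NaH, THF, 0 °C; (b) 8, n-BuLi, THF, –78 °C; (a) added to (b), –78 → –20 °C; H2O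
Reagents that add atoms: none
Why: Bromine–lithium exchange at –78 °C is faster than any attack on the benzyl or allyl ethers, and 1,2-addition of the aryllithium to the pre-formed sodium salt of the salicylaldehyde gives the acid-labile o-hydroxybenzhydrol directly, with no acidic deprotection and only one equivalent of the ring D fragment.

Step 7
Reactants: 11 racemic ring A/ring D o-hydroxybenzhydrol; 12 benzyloxyacetaldehyde
Product: 16 (3R,4S)-4-[4-(allyloxy)-2,3-bis(benzyloxy)phenyl]-3,7,8-tris(benzyloxy)chroman-2-ol (3,4-trans lactol; both C2 anomers), via o-quinone methide 13 (not isolated), via enamine 14 (not isolated), via open-chain phenol aldehyde 15 (not isolated)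
Conditions: (S)-2-[diphenyl(trimethylsilyloxy)methyl]pyrrolidine (20 mol %), ClCH2CO2H (20 mol %), 12 (3 equiv, slow addition), CH2Cl2, 0 °C → rt
Reagents that add atoms: none
Why: The acid should dehydrate both enantiomers of 11 to the same planar E-configured ring A methide 13 (or its O-protonated benzhydryl cation) while the amine condenses with 12 to the anti E-enamine 14, whose α-carbon (future C3) adds to the methide carbon (future C4) in a Michael-type step that rearomatises ring A, and hydrolysis of the iminium ion then releases 15 and the catalyst. The closest known reaction type is the diarylprolinol silyl ether-catalysed formal [4+2] annulation of enolisable aldehydes with o-quinone methides made in situ, and alkoxyacetaldehydes are established donors in the same enamine manifold with nitroalkenes. Ring C closes by reversible 6-exo-trig hemiacetalisation of the ring A phenol O1 onto the C2 aldehyde, so C2 stays an anomeric mixture that is erased in step 8. C3 is controlled by the diphenyl(silyloxy)methyl group of the (S)-catalyst, which shields one enamine face and, as in the analogous nitroalkene additions, should give 3R (3α-OBn). C4 is controlled by the synclinal approach of the E-enamine to the E-methide, which gives the syn Michael adduct, that is the 3,4-trans lactol with the ring D aryl group 4β. The step needs methide formation on ring A only, secured because ring A alone has a free ortho OH and the ring D para oxygen is allylated, and it needs 12 to act as donor rather than self-condense, which slow addition should secure.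

Step 8
Reactants: 16 3,4-trans lactol
Product: 17 (3R,4S)-4-[4-(allyloxy)-2,3-bis(benzyloxy)phenyl]-3,7,8-tris(benzyloxy)chroman-2-one
Conditions: Dess–Martin periodinane, CH2Cl2, 0 °C → rt
Reagents that add atoms: none
Why: Dess–Martin oxidation of the lactol to the lactone; C3 should hold because the 3,4-trans lactone is also the thermodynamically preferred epimer.

Step 9
Reactants: 17 3,4-trans lactone
Product: 18 (2R,3R)-3-[4-(allyloxy)-2,3-bis(benzyloxy)phenyl]-2-(benzyloxy)-3-[3,4-bis(benzyloxy)-2-hydroxyphenyl]-N-methoxy-N-methylpropanamide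
Conditions: MeNH(OMe)·HCl, iPrMgCl, THF, –20 → 0 °C; H2O
Reagents that add atoms: N,O-dimethylhydroxylamine hydrochloride CNOC.Cl
Why: Aminolysis of the aryl ester by the magnesium amide (Weinreb amide synthesis) opens ring C and frees the ring A phenol, and the stable phenoxide makes the opening irreversible.

Step 10
Reactants: 18 Weinreb amide; 19 1-(benzyloxy)-4-bromobenzene
Product: 21 (2R,3R)-3-[4-(allyloxy)-2,3-bis(benzyloxy)phenyl]-2-(benzyloxy)-1-[4-(benzyloxy)phenyl]-3-[3,4-bis(benzyloxy)-2-hydroxyphenyl]propan-1-one, via Grignard reagent 20 (not isolated)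
Conditions: 19, Mg, THF, reflux; then 18 (20 in 3 equiv), THF, –20 → 0 °C; H2O
Reagents that add atoms: none
Why: Weinreb ketone synthesis; the first equivalent of Grignard reagent deprotonates the phenol and the next forms the chelated tetrahedral adduct that collapses only on quench, so over-addition and C3 enolisation should both be avoided.

Step 11
Reactants: 21 α-benzyloxy aryl ketone
Product: 22 (1S,2R,3R)-3-[4-(allyloxy)-2,3-bis(benzyloxy)phenyl]-2-(benzyloxy)-1-[4-(benzyloxy)phenyl]-3-[3,4-bis(benzyloxy)-2-hydroxyphenyl]propan-1-ol (flavan C2 = S; 2,3-anti)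
Conditions: Zn(BH4)2 (stock solution in Et2O), Et2O–CH2Cl2, –40 → –10 °C; H2O
Reagents that add atoms: none
Why: Chelation-controlled reduction; zinc bridges the ketone oxygen and the C3 benzyloxy oxygen and hydride enters anti to the bulky C4 diarylmethyl group to give the 2,3-anti (2S) alcohol, whereas chelate-controlled addition of the aryl Grignard reagent to the lactol would give the 2,3-syn epimer, which after inversion ends in the wrong 2,3-trans flavan.

Step 12
Reactants: 22 2,3-anti phenol alcohol
Product: 23 (2R,3R,4S)-4-[4-(allyloxy)-2,3-bis(benzyloxy)phenyl]-3,7,8-tris(benzyloxy)-2-[4-(benzyloxy)phenyl]chroman (2α-aryl 3α-OBn 4β-aryl; 2,3-cis-3,4-trans)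
Conditions: PPh3, DIAD, toluene, 0 °C
Reagents that add atoms: none
Why: Intramolecular Mitsunobu etherification (6-exo-tet SN2); the ring A phenoxide displaces the C2 oxyphosphonium group with inversion, turning the 2S alcohol into the 2R, 2,3-cis flavan, and the non-polar solvent and low temperature disfavour ionisation.

Step 13
Reactants: 23 protected upper flavan with ring D allyl ether
Product: 24 as 23 but ring D = 5-allyl-2,3-bis(benzyloxy)-4-hydroxyphenyl (free OH on C8a and allyl on C4a of ring D)
Conditions: N,N-diethylaniline, 190 °C, argon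
Reagents that add atoms: none
Why: Aromatic Claisen rearrangement; of the two ortho positions only C4a of ring D carries hydrogen, so the [3,3] shift and tautomerisation can end only there, and no stereocentre is touched.

Step 14
Reactants: 24 ring D allylphenol
Product: 25 as 24 but ring D = 2,3-bis(benzyloxy)-4-hydroxy-5-[(E)-prop-1-enyl]phenyl
Conditions: RuClH(CO)(PPh3)3 (5 mol %), toluene, 90 °C
Reagents that add atoms: none
Why: Ruthenium hydride-catalysed alkene isomerisation moves the double bond into conjugation with ring D, as known for allylphenols, and the alkene geometry does not matter for the later metathesis.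

Step 15
Reactants: 26 1-(benzyloxy)-4-vinylbenzene; 27 allyl methyl carbonate
Product: 28 (E)-3-[4-(benzyloxy)phenyl]allyl methyl carbonate
Conditions: second-generation Hoveyda–Grubbs catalyst (2 mol %), 27 (3 equiv), CH2Cl2, 40 °C
Reagents that add atoms: none
Why: Olefin cross-metathesis of a styrene with an excess of a simple allylic carbonate gives the thermodynamically preferred E-cinnamyl carbonate with loss of ethene.

Step 16
Reactants: 25 ring D propenylphenol; 28 cinnamyl carbonate
Product: 29 as 25 but the ring D phenol oxygen carries an (R)-1-[4-(benzyloxy)phenyl]allyl group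
Conditions: [Ir(cod)Cl]2 (2 mol %), (Ra,Rc,Rc)-binaphthol N,N-bis(1-phenylethyl)phosphoramidite (4 mol %), TBD (8 mol %), THF, 50 °C
Reagents that add atoms: none
Why: Iridium-catalysed asymmetric allylic etherification; the cyclometallated iridium phosphoramidite complex ionises the linear carbonate, the released methoxide deprotonates the phenol, and the phenoxide attacks the aryl-bearing allyl terminus, so the branched ether forms and the catalyst sets C2 of ring F (β-aryl), as known for 2-alkenylphenols.

Step 17
Reactants: 29 branched allyl aryl ether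
Product: 30 flav-3-ene: upper unit of 23 bonded through C4 to C6 of (2R)-7,8-bis(benzyloxy)-2-[4-(benzyloxy)phenyl]-2H-chromene (2β-aryl)
Conditions: second-generation Grubbs catalyst (5 mol %), CH2Cl2, 40 °C
Reagents that add atoms: none
Why: Ring-closing metathesis of the terminal vinyl group onto the propenyl group closes the six-membered ring F as the 2H-chromene with loss of propene and leaves C2 untouched.

Step 18
Reactants: 30 flav-3-ene
Product: 31 hepta-O-benzyl target: lower unit (2S,3R,4R)-7,8-bis(benzyloxy)-2-[4-(benzyloxy)phenyl]chroman-3,4-diol (2β-aryl 3α-OH 4α-OH)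
Conditions: OsO4 (5 mol %), NMO, acetone–THF–H2O, 0 °C → rt
Reagents that add atoms: osmium tetroxide O=[Os](=O)(=O)=O; N-methylmorpholine N-oxide C[N+]1([O-])CCOCC1; water O
Why: Catalytic OsO4/NMO syn-dihydroxylation; the reagent adds to C3=C4 from the α face, anti to the β-aryl group at C2, which is the known course for flav-3-enes and gives the 2,3-trans-3,4-cis diol.

Step 19
Reactants: 31 hepta-O-benzyl target
Product: 32 (2R,3R,4S)-2-(4-hydroxyphenyl)-4-[(2S,3R,4R)-3,4,7,8-tetrahydroxy-2-(4-hydroxyphenyl)chroman-6-yl]chroman-3,7,8-triol (target)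
Conditions: H2 (1 atm), Pd(OH)2/C, THF–MeOH, rt, neutral, stopped at the end of uptake; handled under argon
Reagents that add atoms: none
Why: Catalytic hydrogenolysis cleaves the six aryl benzyl ethers and the C3 alkyl benzyl ether, while in neutral medium the ring C2–O1 bonds and the lower C4–OH, which need acid activation to be reduced, should persist.

## Compound list

1 | 2,3,4-trihydroxybenzaldehyde | O=Cc1ccc(O)c(O)c1O | starting material
2 | 3,4-bis(benzyloxy)-2-hydroxybenzaldehyde | O=Cc1ccc(OCc2ccccc2)c(OCc2ccccc2)c1O | intermediate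
3 | 2,3-dihydroxybenzaldehyde | O=Cc1cccc(O)c1O | starting material
4 | 2,3-bis(benzyloxy)benzaldehyde | O=Cc1cccc(OCc2ccccc2)c1OCc1ccccc1 | intermediate
5 | 2,3-bis(benzyloxy)phenyl formate | O=COc1cccc(OCc2ccccc2)c1OCc1ccccc1 | intermediate
6 | 2,3-bis(benzyloxy)phenol | Oc1cccc(OCc2ccccc2)c1OCc1ccccc1 | intermediate
7 | 2,3-bis(benzyloxy)-4-bromophenol | Oc1ccc(Br)c(OCc2ccccc2)c1OCc1ccccc1 | intermediate
8 | 1-(allyloxy)-2,3-bis(benzyloxy)-4-bromobenzene | C=CCOc1ccc(Br)c(OCc2ccccc2)c1OCc1ccccc1 | intermediate
9 | sodium 2,3-bis(benzyloxy)-6-formylphenoxide | [Na+].[O-]c1c(C=O)ccc(OCc2ccccc2)c1OCc1ccccc1 | intermediate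
10 | [4-(allyloxy)-2,3-bis(benzyloxy)phenyl]lithium | [Li]c1ccc(OCC=C)c(OCc2ccccc2)c1OCc1ccccc1 | intermediate
11 | racemic ring A/ring D o-hydroxybenzhydrol | OC(c1ccc(OCc2ccccc2)c(OCc2ccccc2)c1O)c1ccc(OCC=C)c(OCc2ccccc2)c1OCc1ccccc1 | intermediate
12 | benzyloxyacetaldehyde | O=CCOCc1ccccc1 | starting material
13 | (6E)-6-[4-(allyloxy)-2,3-bis(benzyloxy)benzylidene]-2,3-bis(benzyloxy)cyclohexa-2,4-dien-1-one | O=C1C(OCc2ccccc2)=C(OCc2ccccc2)C=C/C1=C\c1ccc(OCC=C)c(OCc2ccccc2)c1OCc1ccccc1 | intermediate
14 | (E)-enamine of 12 and (S)-2-[diphenyl(trimethylsilyloxy)methyl]pyrrolidine | C[Si](C)(C)OC(c1ccccc1)(c1ccccc1)[C@@H]1CCCN1/C=C/OCc1ccccc1 | intermediate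
15 | (2R,3R)-3-[4-(allyloxy)-2,3-bis(benzyloxy)phenyl]-2-(benzyloxy)-3-[3,4-bis(benzyloxy)-2-hydroxyphenyl]propanal | O=C[C@H](OCc1ccccc1)[C@@H](c1ccc(OCC=C)c(OCc2ccccc2)c1OCc1ccccc1)c1ccc(OCc2ccccc2)c(OCc2ccccc2)c1O | intermediate
16 | (3R,4S)-3,4-trans lactol, C2 anomers | OC1Oc2c(ccc(OCc3ccccc3)c2OCc2ccccc2)[C@H](c2ccc(OCC=C)c(OCc3ccccc3)c2OCc2ccccc2)[C@H]1OCc1ccccc1 | intermediate
17 | (3R,4S)-3,4-trans lactone | O=C1Oc2c(ccc(OCc3ccccc3)c2OCc2ccccc2)[C@H](c2ccc(OCC=C)c(OCc3ccccc3)c2OCc2ccccc2)[C@H]1OCc1ccccc1 | intermediate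
18 | Weinreb amide with free ring A phenol | CON(C)C(=O)[C@H](OCc1ccccc1)[C@@H](c1ccc(OCC=C)c(OCc2ccccc2)c1OCc1ccccc1)c1ccc(OCc2ccccc2)c(OCc2ccccc2)c1O | intermediate
19 | 1-(benzyloxy)-4-bromobenzene | Brc1ccc(OCc2ccccc2)cc1 | starting material
20 | [4-(benzyloxy)phenyl]magnesium bromide | Br[Mg]c1ccc(OCc2ccccc2)cc1 | intermediate
21 | α-benzyloxy ring B aryl ketone | O=C(c1ccc(OCc2ccccc2)cc1)[C@H](OCc1ccccc1)[C@@H](c1ccc(OCC=C)c(OCc2ccccc2)c1OCc1ccccc1)c1ccc(OCc2ccccc2)c(OCc2ccccc2)c1O | intermediate
22 | 2,3-anti (2S) phenol alcohol | O[C@@H](c1ccc(OCc2ccccc2)cc1)[C@H](OCc1ccccc1)[C@@H](c1ccc(OCC=C)c(OCc2ccccc2)c1OCc1ccccc1)c1ccc(OCc2ccccc2)c(OCc2ccccc2)c1O | intermediate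
23 | protected 2,3-cis-3,4-trans upper flavan, ring D allyl ether | C(c1ccccc1)Oc1ccc([C@H]2Oc3c(ccc(OCc4ccccc4)c3OCc3ccccc3)[C@H](c3ccc(OCC=C)c(OCc4ccccc4)c3OCc3ccccc3)[C@H]2OCc2ccccc2)cc1 | intermediate
24 | Claisen product, ring D allylphenol | C(c1ccccc1)Oc1ccc([C@H]2Oc3c(ccc(OCc4ccccc4)c3OCc3ccccc3)[C@H](c3cc(CC=C)c(O)c(OCc4ccccc4)c3OCc3ccccc3)[C@H]2OCc2ccccc2)cc1 | intermediate
25 | ring D (E)-propenylphenol | C(c1ccccc1)Oc1ccc([C@H]2Oc3c(ccc(OCc4ccccc4)c3OCc3ccccc3)[C@H](c3cc(/C=C/C)c(O)c(OCc4ccccc4)c3OCc3ccccc3)[C@H]2OCc2ccccc2)cc1 | intermediate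
26 | 1-(benzyloxy)-4-vinylbenzene | C=Cc1ccc(OCc2ccccc2)cc1 | starting material
27 | allyl methyl carbonate | C=CCOC(=O)OC | starting material
28 | (E)-3-[4-(benzyloxy)phenyl]allyl methyl carbonate | COC(=O)OC/C=C/c1ccc(OCc2ccccc2)cc1 | intermediate
29 | (R)-branched allyl aryl ether | C(c1ccccc1)Oc1ccc([C@H]2Oc3c(ccc(OCc4ccccc4)c3OCc3ccccc3)[C@H](c3cc(/C=C/C)c(O[C@@H](c4ccc(OCc5ccccc5)cc4)C=C)c(OCc4ccccc4)c3OCc3ccccc3)[C@H]2OCc2ccccc2)cc1 | intermediate
30 | flav-3-ene (ring F closed, 2β-aryl) | C(c1ccccc1)Oc1ccc([C@H]2Oc3c(ccc(OCc4ccccc4)c3OCc3ccccc3)[C@H](c3cc4c(c(OCc5ccccc5)c3OCc3ccccc3)O[C@@H](c3ccc(OCc5ccccc5)cc3)C=C4)[C@H]2OCc2ccccc2)cc1 | intermediate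
31 | hepta-O-benzyl target | C(c1ccccc1)Oc1ccc([C@H]2Oc3c(ccc(OCc4ccccc4)c3OCc3ccccc3)[C@H](c3cc4c(c(OCc5ccccc5)c3OCc3ccccc3)O[C@@H](c3ccc(OCc5ccccc5)cc3)[C@H](O)[C@@H]4O)[C@H]2OCc2ccccc2)cc1 | intermediate
32 | (2R,3R,4S)-2-(4-hydroxyphenyl)-4-[(2S,3R,4R)-3,4,7,8-tetrahydroxy-2-(4-hydroxyphenyl)chroman-6-yl]chroman-3,7,8-triol | Oc1ccc([C@H]2Oc3c(ccc(O)c3O)[C@H](c3cc4c(c(O)c3O)O[C@@H](c3ccc(O)cc3)[C@H](O)[C@@H]4O)[C@H]2O)cc1 | target

## Step count and risks

Total step count: 19.
Longest linear sequence: 17 (from 3: steps 2–14 and 16–19).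

**Step 7.** The methide is stabilised by four oxygen donors and may be too weak an electrophile. Self-aldolisation of the aldehyde or reversible attack by the catalyst nitrogen could then outrun C–C bond formation, and facial selectivity at C4 may be poor.

The fallback sets out from 2 and 8 and returns at 17.
- Wittig olefination of 2 with ethyl (triphenylphosphoranylidene)acetate gives ethyl (E)-3-[3,4-bis(benzyloxy)-2-hydroxyphenyl]acrylate F1.
- Heating F1 in N,N-diethylaniline isomerises and lactonises it to 7,8-bis(benzyloxy)coumarin F2.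
- Compound 8 is converted by way of aryllithium 10 and B(OiPr)3, followed by mild acid, into [4-(allyloxy)-2,3-bis(benzyloxy)phenyl]boronic acid F3.
- Rhodium-catalysed asymmetric 1,4-addition of F3 to F2 (Rh(acac)(C2H4)2, (S)-SEGPHOS, dioxane–H2O, 60 °C) sets C4 in (4S)-4-[4-(allyloxy)-2,3-bis(benzyloxy)phenyl]-7,8-bis(benzyloxy)chroman-2-one F4.
- Enolisation (KHMDS, THF, –78 °C) and hydroxylation with 2-(phenylsulfonyl)-3-phenyloxaziridine anti to the C4 aryl group gives the 3,4-trans 3-hydroxy lactone F5.
- O-benzylation of F5 with benzyl 2,2,2-trichloroacetimidate and catalytic TfOH gives 17.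

**Step 12.** The p-alkoxybenzylic oxyphosphonium ion may ionise. Inversion would then be lost and closure would drift to the more stable 2,3-trans ring. Elimination to the enol ether is a second possible loss.

**Step 16.** The phenol has substituents in both ortho positions and may react slowly or at the linear terminus. Reversible ionisation of the electron-rich branched ether may also erode regio- and stereoselectivity.

The fallback sets out from 25 and returns at 30, bypassing steps 16 and 17.
- Oxidative cleavage of the propenyl group (OsO4 cat., NaIO4, 2,6-lutidine, dioxane–H2O) gives the ring D salicylaldehyde F6.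
- F6 is heated with dibenzylamine and (E)-2-[4-(benzyloxy)phenyl]vinylboronic acid F7, which is obtained by hydroboration–hydrolysis of 1-(benzyloxy)-4-ethynylbenzene.
- The sequence is a Petasis borono-Mannich reaction, loss of the amine to a ring D o-quinone methide, and 6π-oxa-electrocyclisation.
- It gives 30 together with its ring F C2 epimer F8. The two are diastereomers because ring C is already fixed, and they are separated by chromatography.

## Further compounds

F1 | step 7 | ethyl (E)-3-[3,4-bis(benzyloxy)-2-hydroxyphenyl]acrylate | CCOC(=O)/C=C/c1ccc(OCc2ccccc2)c(OCc2ccccc2)c1O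
F2 | step 7 | 7,8-bis(benzyloxy)coumarin | O=c1ccc2ccc(OCc3ccccc3)c(OCc3ccccc3)c2o1
F3 | step 7 | [4-(allyloxy)-2,3-bis(benzyloxy)phenyl]boronic acid | OB(O)c1ccc(OCC=C)c(OCc2ccccc2)c1OCc1ccccc1
F4 | step 7 | (4S)-4-[4-(allyloxy)-2,3-bis(benzyloxy)phenyl]-7,8-bis(benzyloxy)chroman-2-one | O=C1C[C@@H](c2ccc(OCC=C)c(OCc3ccccc3)c2OCc2ccccc2)c2ccc(OCc3ccccc3)c(OCc3ccccc3)c2O1
F5 | step 7 | 3,4-trans 3-hydroxy lactone | O=C1[C@H](O)[C@@H](c2ccc(OCC=C)c(OCc3ccccc3)c2OCc2ccccc2)c2ccc(OCc3ccccc3)c(OCc3ccccc3)c2O1
F6 | step 16 | ring D salicylaldehyde | C(c1ccccc1)Oc1ccc([C@H]2Oc3c(ccc(OCc4ccccc4)c3OCc3ccccc3)[C@H](c3cc(C=O)c(O)c(OCc4ccccc4)c3OCc3ccccc3)[C@H]2OCc2ccccc2)cc1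
F7 | step 16 | (E)-2-[4-(benzyloxy)phenyl]vinylboronic acid | OB(O)/C=C/c1ccc(OCc2ccccc2)cc1
F8 | step 16 | ring F C2 epimer of 30 | C(c1ccccc1)Oc1ccc([C@H]2Oc3c(ccc(OCc4ccccc4)c3OCc3ccccc3)[C@H](c3cc4c(c(OCc5ccccc5)c3OCc3ccccc3)O[C@H](c3ccc(OCc5ccccc5)cc3)C=C4)[C@H]2OCc2ccccc2)cc1
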